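(The data are simulated with constants of no real substance; the scatter is artificial.)

the same everywhere: reagent in the second phase 0.585 M
- spring: substrate 0.30 M; run made earlier
- autumn: substrate 0.68 M; run made earlier
- flask: substrate 0.45 M; time 6.0 d; volume of the second phase over the first 1.0

| run | time / d | target / % |
|---|---|---|
| spring | 0.250 | 2.9 |
| spring | 0.417 | 8.1 |
| spring | 0.625 | 12.4 |
| spring | 1.04 | 18.1 |
| spring | 1.67 | 20.0 |
| spring | 2.50 | 21.7 |
| spring | 4.00 | 20.9 |
| autumn | 0.208 | 4.0 |
| autumn | 0.500 | 6.2 |
| autumn | 1.04 | 10.8 |
| autumn | 1.67 | 12.1 |
| autumn | 2.00 | 13.3 |
| autumn | 3.00 | 9.7 |
| autumn | 4.00 | 8.4 |

(standard deviation of a reading: 1 percentage point)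

- percent here means substrate units held: one side product counts as two
- in the second phase: reagent in the second phase; everything else is in the first
- charges count per volume of the first phase; a concentration in a rate is the amount of a species over the volume of its own phase; every rate counts per litre of the first phase
- the earlier runs were read with a standard deviation of 1 percentage point
- steps under discussion: substrate + reagent in the reaction phase -> target; reagent in the reaction phase <-> reagent in the second phase; substrate + target -> side product; target <-> isomer of the product
- the earlier runs hold the two phases in the same ratio of volumes as the flask asked about

- west: doubling the amount of reagent in the second phase, all else as stated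
- south-east: doubling the transfer coefficient of the reagent in the second phase, all else as stated

- target at 6.0 d, in percent of the substrate charged
- the change that raises the amount of target at 6.0 d, in percent of the substrate charged most ("none" if none brings more than 2 percentage points) (west / south-east / none)
- amount of target at 6.0 d, in percent of the substrate charged, after west

Equivalents were the unit I counted in. I folded the charges into one number, the reagent equivalents, meaning the reagent charged in the second phase over the substrate charged, each counted as an amount. It came to 1.95 for spring, 0.860 for autumn and 1.30 for the flask, and it says how much reagent each unit of substrate can draw on.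

At 4.00 d, spring held 20.9 % of its charge as target and autumn 8.4 %, so I drew a power line through those two readings, with exponent 1.11. That line put the flask at 13.3 %. I committed to this share for 6.0 d, though it belongs to the earlier time. West doubles the equivalents to 2.60, where the line gave 28.8 %. The transfer coefficient does not enter the number, so I chose west.

Was one number enough? The peak readings, 21.7 % and 13.3 %, gave an exponent of 0.598 instead, so time counts as well. Both runs also held the same reagent charge, so doubling the reagent was untested.

The forecast gave 13 % (8 % to 18 %) and chose west at 23 % (16 % to 30 %), taking doubling as “much like halving the substrate charge”.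

The flask held 13.1 % of its charge as target at 6.0 d, and west was best at 17.9 %, a gain of 4.8 percentage points against 0.11 points for south-east.

    substrate + reagent in the reaction phase → target (k = 2.70 × 10⁻⁵ L mol⁻¹ s⁻¹)
    reagent in the reaction phase ⇌ reagent in the second phase, rate k2*([reagent in the reaction phase] - [reagent in the second phase]/K2) per volume of the first phase (partition coefficient = 1.60, kL = 2.20 × 10⁻⁵ s⁻¹)
    substrate + target → side product (k = 2.70 × 10⁻⁵ L mol⁻¹ s⁻¹)
    target ⇌ isomer of the product (K = 2.30, k = 6.00 × 10⁻⁶ s⁻¹)

My line, with its share for 4.00 d, stood 11 points above the flask after west at 6.0 d. The neighbour flask charged with 1.1 M of substrate has 0.532 equivalents, where the line gives 4.93 % for 4.00 d, and that neighbour held 3.30 % of its charge as target at 6.0 d.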